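**Plan**

1. Retrosynthetic cuts, in order: (a) the O–C4 and CH(iPr)–C5 bonds of the dihydropyran (retro-oxa-Diels–Alder, caryophyllene numbering); (b) the C=CH(iPr) bond (retro-Knoevenagel); (c) one C(=O)–C(CH3)2 bond of the six-membered trione ring, from the ring carbonyl next to the CH2-derived carbon to the gem-dimethyl carbon that also carries the central ketone (retro-Claisen); (d) the CH2–C(=O) bond of the open-chain diketo ester (acyl transfer from dimethylketene β-lactone dimer).
2. Enabling features: the carbocycle is a fully C-methylated triketide. Its gem-dimethyl carbon is the α-carbon of an isopropyl ketone and the neighbouring ring carbonyl is an ester carbon in the open chain. The closed 1,3,5-trione has a single CH2 between two carbonyls, which becomes a 2-alkylidene-1,3-dione (1-oxadiene) that the strained E-trisubstituted C4=C5 alkene of the nine-membered ring traps.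
3. Forward: a C8 acyl donor and methyl acetate give the open chain; one flask then closes the carbocycle (Claisen), attaches the isobutylidene carbon (Knoevenagel) and closes the pyran onto (−)-β-caryophyllene ([4+2]).
4. Stereochemistry: C1 and C9 come with natural (−)-β-caryophyllene. C4, C5 and the isopropyl-bearing carbon are set in the cycloaddition (suprafacial addition to the E alkene, attack on the exposed outer face of the nine-membered ring, oxadiene over the C4-methyl/C6 side).

Key step: step 3

Remark: the trione intermediate has a mirror plane through its CH2 carbon and the opposite carbonyl, so its two acyl–C(CH3)2 bonds next to the CH2 are equivalent and either carbonyl oxygen can enter the pyran with the same product; the bond closed in the Claisen step is therefore the bond between the conjugated ring ketone carbon of the target and its C(CH3)2 neighbour; natural (1R,9S,4E)-(−)-β-caryophyllene is taken as the commercial source of the cyclobutane stereocentres.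

**Route**

Step 1
Reactants: 1 2,2,4,4-tetramethylcyclobutane-1,3-dione
Product: 2 3,3-dimethyl-4-(propan-2-ylidene)oxetan-2-one (dimethylketene β-lactone dimer)
Conditions: AlCl3 (cat.), chlorobenzene, 135 °C; distillation
Reagents that add atoms: none
Why: Lewis-acid-catalysed isomerisation of the cyclobutane-1,3-dione to the enol β-lactone (C-acyl to O-acyl rearrangement through an acylium/aluminium enolate pair), a known interconversion of ketene dimers in which no stereocentre is formed.

Step 2
Reactants: 2 3,3-dimethyl-4-(propan-2-ylidene)oxetan-2-one; 3 methyl acetate
Product: 5 methyl 4,4,6-trimethyl-3,5-dioxoheptanoate, via lithium enolate of methyl acetate 4 (not isolated)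
Conditions: 3, LiN(SiMe3)2, THF, −78 °C; then 2, −78 to 0 °C; AcOH quench
Reagents that add atoms: none
Why: Claisen-type C-acylation of the ester enolate at the strained lactone carbonyl with acyl–oxygen cleavage, the liberated isopropyl ketone enolate being protonated at once by the far more acidic β-keto ester CH2 so that one equivalent of base suffices and no stereocentre is formed.

Step 3
Reactants: 5 methyl 4,4,6-trimethyl-3,5-dioxoheptanoate; 6 isobutyraldehyde; 7 (−)-β-caryophyllene
Product: 10 myrtucommulone K, via syncarpic acid 8 (not isolated), via isobutylidenesyncarpic acid 9 (not isolated)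
Conditions: KOtBu (2.2 equiv), THF, 0 to 50 °C; then AcOH (5 equiv), 6, 7, 70 °C, sealed tube
Reagents that add atoms: none
Why: tert-Butoxide forms the tertiary enolate at C6 of 5, which adds 6-exo-trig to the C1 ester carbonyl and expels methoxide (Claisen/Dieckmann condensation, as in dimedone-type ring closures and in the polyketide Claisen cyclisation that builds phloroglucinol rings), the new trione 8 leaving the equilibrium as its potassium enolate. AcOH sets 8 free, and its single CH2, flanked by two carbonyls, condenses with 6 under acetate catalysis (Knoevenagel) to the 2-alkylidene-1,3-dione 9, a fixed s-cis 1-oxadiene. 9 then adds to the strained E C4=C5 bond of 7 in a concerted inverse-electron-demand oxa-[4+2] cycloaddition that closes the dihydropyran, the closest known type being the domino Knoevenagel/hetero-Diels–Alder reaction of cyclic 1,3-diones with aldehydes and alkenes. Oxygen bonds to the more substituted C4 and the alkylidene carbon to C5, as the polarisation of the oxadiene demands, and the unstrained exocyclic C8 methylene is left alone. Suprafacial addition to the E alkene fixes C4–CH3 trans to C5–H, attack on the exposed outer face of the nine-membered ring (the face that peracids also use, dictated by the C1/C9 ring fusion) sets C4 and C5, and the isopropyl carbon follows from the transition state in which the isopropyl group is outside on the oxadiene and the trione ring lies over the C4–CH3/C6 side of the alkene, away from the C3–C2–C1 bridge to the cyclobutane. The step thus needs facial and endo/exo selectivity, which the conformational bias of the trans-cyclononene and the bulk of the gem-dimethyl groups of 9 are expected to supply.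

**Compound list**

1 | 2,2,4,4-tetramethylcyclobutane-1,3-dione | CC1(C)C(=O)C(C)(C)C1=O | starting material
2 | 3,3-dimethyl-4-(propan-2-ylidene)oxetan-2-one (dimethylketene β-lactone dimer) | CC(C)=C1OC(=O)C1(C)C | intermediate
3 | methyl acetate | COC(C)=O | starting material
4 | lithium enolate of methyl acetate (not isolated) | C=C(OC)O[Li] | intermediate
5 | methyl 4,4,6-trimethyl-3,5-dioxoheptanoate | COC(=O)CC(=O)C(C)(C)C(=O)C(C)C | intermediate
6 | isobutyraldehyde (2-methylpropanal) | CC(C)C=O | starting material
7 | (−)-β-caryophyllene, (1R,4E,9S)-4,11,11-trimethyl-8-methylidenebicyclo[7.2.0]undec-4-ene | C/C1=C\CCC(=C)[C@H]2CC(C)(C)[C@@H]2CC1 | starting material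
8 | syncarpic acid, 2,2,4,4-tetramethylcyclohexane-1,3,5-trione (formed as its potassium enolate, set free by AcOH, not isolated) | CC1(C)C(=O)CC(=O)C(C)(C)C1=O | intermediate
9 | isobutylidenesyncarpic acid, 2,2,4,4-tetramethyl-6-(2-methylpropylidene)cyclohexane-1,3,5-trione (not isolated) | CC(C)C=C1C(=O)C(C)(C)C(=O)C(C)(C)C1=O | intermediate
10 | myrtucommulone K: dihydropyran adduct with the enol ether oxygen on C4 and CH(iPr) on C5 of the caryophyllene unit, both on the face that epoxidation uses; C4–CH3 trans to C5–H; isopropyl cis to C4–CH3; C1, C9 and the exocyclic methylene as in 7 | C=C1CC[C@H]2[C@@H](C(C)C)C3=C(O[C@]2(C)CC[C@@H]2[C@@H]1CC2(C)C)C(C)(C)C(=O)C(C)(C)C3=O | target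

**Count and risks**

Total step count: 3. Longest linear sequence: 3 steps (1 → 2 → 5 → 10).

Steps most likely to fail:

1. Step 3. The Claisen closure may stall, because deprotonation of the C2 methylene deactivates the ester towards the hindered tertiary enolate and alkoxide may cleave the 1,3-diketone by retro-Claisen reaction; poor endo/exo discrimination in the cycloaddition is a second risk. Fallback, setting out from 5 and coming back at 10, with the order of ring formation reversed: condensation of 5 with 6 (piperidinium acetate, toluene, 90 °C) in the presence of 7 should give the alkylidene keto ester methyl (2Z)-4,4,6-trimethyl-2-(2-methylpropylidene)-3,5-dioxoheptanoate F1. Its ketone-based oxadiene should add to the C4=C5 bond of 7 to give seco-myrtucommulone K methyl ester F2, the dihydropyran that carries the ester on the enol ether β-carbon and the C(CH3)2–CO–CH(CH3)2 chain on the enol ether carbon, with the stereocentres of 10. In this compound the former CH2 is part of the enol ether, so the isopropyl ketone C–H is the only acidic one, and the ring holds the ester cis to the chain. KN(SiMe3)2 (THF, −78 °C to room temperature) should then close the same C(=O)–C(CH3)2 bond by Dieckmann condensation with loss of methoxide and give 10 directly.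

2. Step 2. The ester enolate may self-condense, or the liberated ketone enolate may acylate a second molecule of 2 (chain growth) instead of being protonated. Fallback, setting out from 2 and coming back at 5: Meldrum's acid (2,2-dimethyl-1,3-dioxane-4,6-dione) is acylated by 2 (pyridine, 4-(dimethylamino)pyridine cat., CH2Cl2, 0 °C to room temperature). This should give 5-(1-hydroxy-2,2,4-trimethyl-3-oxopentylidene)-2,2-dimethyl-1,3-dioxane-4,6-dione F3, whose strongly acidic enol quenches the liberated enolate at once and cannot self-condense. Heating in MeOH should then give 5 by acylketene formation and methanol capture.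

3. Step 1. AlCl3 may trigger ring-opening polymerisation of the β-lactone to polyester, or the isomerisation may stay incomplete. Fallback, setting out from 1 and coming back at 5, with the dione itself as acyl donor: addition of 4 (from 3 and LiN(SiMe3)2, THF, −78 °C) to one strained ketone of 1 should give methyl 2-(1-hydroxy-2,2,4,4-tetramethyl-3-oxocyclobutyl)acetate F4 as its lithium alkoxide. On warming this should open by retro-aldol fragmentation with release of ring strain, the same cleavage by which alkoxides open 1, to the enolate of 5, set free by AcOH.

**Further compounds**

F1 | step 3 | methyl (2Z)-4,4,6-trimethyl-2-(2-methylpropylidene)-3,5-dioxoheptanoate | COC(=O)/C(=C\C(C)C)C(=O)C(C)(C)C(=O)C(C)C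
F2 | step 3 | seco-myrtucommulone K methyl ester (dihydropyran with CO2CH3 on the enol ether β-carbon and a 2,4-dimethyl-3-oxopentan-2-yl chain on the enol ether carbon, stereocentres as in 10) | C=C1CC[C@H]2[C@@H](C(C)C)C(C(=O)OC)=C(O[C@]2(C)CC[C@@H]2[C@@H]1CC2(C)C)C(C)(C)C(=O)C(C)C
F3 | step 2 | 5-(1-hydroxy-2,2,4-trimethyl-3-oxopentylidene)-2,2-dimethyl-1,3-dioxane-4,6-dione | CC(C)C(=O)C(C)(C)C(O)=C1C(=O)OC(C)(C)OC1=O
F4 | step 1 | methyl 2-(1-hydroxy-2,2,4,4-tetramethyl-3-oxocyclobutyl)acetate | COC(=O)CC1(O)C(C)(C)C(=O)C1(C)C
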